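## Structural features

Gnetofuran A is a 2,3-dihydrobenzofuran (ring A fused to the five-membered ring O1–C2–C3–C3a–C7a). It carries a guaiacyl ring (4-hydroxy-3-methoxyphenyl, joined through C1′) on C2, a hydroxymethyl group on C3, a methoxy group on C7 and, on C5, an (E)-ethenyl bridge to a resorcinol ring. The only stereocentres, C2 (R) and C3 (S), are adjacent and trans on the five-membered ring. C2 is a benzylic ether para to a free phenol, so the O1–C2 bond can open to a para-quinone methide under acid or base. That makes C2 epimerisable towards the more stable trans isomer, and it also makes the ring easy to close late. C3 carries only carbon substituents and hydrogen and cannot be corrected once set. Its absolute configuration is the real difficulty, together with the sensitivity of the electron-rich stilbene and the three free phenols to oxidants, strong acid and light. The key step exploits the fact that C2 and C3 each bear one aryl group (C1′ on C2, C3a of ring A on C3), beside an oxygen on C2 and a CH2O group on C3. This is the pattern left by adding two aryl groups across an (E)-3-oxypropenyl boron compound, with boron holding the place of the C2 oxygen.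

## Logic of the disconnections

**22 ⇒ 21.** The four O–Si bonds (guaiacyl oxygen, two resorcinol oxygens, primary oxygen) are cut. The free phenols beside the C2 ether and the stilbene are the most fragile array, so they are released last and together. All earlier steps then handle a non-phenolic molecule. The forward step must remove three kinds of silyl ether with one reagent without base-induced opening of O1–C2.

**21 ⇒ 16 + 20.** The C=C bond of the C5 arm is cut. It is the only link to the resorcinol ring, and olefination of an aryl aldehyde with a benzyl phosphonate gives the (E)-alkene. This makes the route convergent and takes the alkene out of the chiral core. The base must leave the aryl silyl ethers and C2 untouched.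

**20 ⇒ 19 ⇒ 18 ⇒ 17.** The C–P bond, the benzylic C–Br bond (from C–O) and the O–Si bonds are cut in turn. The demand is chemoselective exchange of the benzylic silyl ether in the presence of two aryl silyl ethers.

**16 ⇒ 14 (through 15).** The O1–C2 bond is cut. C2 is benzylic to a para-oxygenated ring, so the bond forms by capture of a C2 cation by the ring A phenol, and trans is the stable arrangement. The heterocycle becomes an acyclic 1,2-diaryl-1,3-diol derivative, and the same acid releases the aldehyde. The acid must remove the methoxymethyl and dioxolane groups but leave both silyl ethers, and ring closure must outrun loss of the C3 proton.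

**14 ⇒ 13.** The C2–O bond is traced back to a C2–B bond. Boron survives C–C bond formation and is exchanged for oxygen with retention. The oxidation must not strip the aryl silyl ether.

**13 ⇒ 12 + 3.** The C2–C1′ and C3–C3a bonds are cut together. Both aryl groups and both stereocentres then come from one catalytic three-component event on a flat alkene. The forward step needs a 1,2-shift from boron in preference to direct boron-to-palladium transfer, and it needs facial control at C3. The (1R,2S) configuration of 13 and 14 corresponds to (2R,3S) in 16, 21 and 22.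

**12 ⇒ 5 + 10 (through 11); 5 ⇒ 4.** The B–C1′ bond and then the O–Si bond are cut. The aryl group is delivered as an organolithium to trigonal boron. The protecting group must survive the organolithium and later acid, and it must leave with fluoride.

**10 ⇒ 8 + 7 (through 9); 7 ⇒ 6.** The alkenyl C–B bond (with its C–H partner), the two B–O bonds and the two C–CH3 bonds of the diol are cut. This leads back to a terminal alkyne and a commercial diketone. The forward steps need terminal, syn hydroboration and a cis diol.

**3 ⇒ 2 ⇒ 1.** The acetal C–O bonds and the O–CH2OMe bond are cut. Both masks fall in one later acid step. The acetal must be formed without exchanging the methoxymethyl ether.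

## Other disconnections considered

**Alternative 1:** The cut is O1–C2 alone, made after C3 exists.

- **Forward key step.** The (S)-diarylpropanol A1, whose stereocentre would come from asymmetric hydrogenation of its alkene precursor, would be treated with Ag2O. Monovalent silver oxidises the guaiacyl phenol to the para-quinone methide, and the ring A phenol adds to the methide carbon (5-exo-trig) to give ester A2.
- **In its favour.** The closure needs no leaving group at C2 and no phenol protection at that stage. Hydrogenation is a mature, scalable way to set C3, and on that point the alternative is the better plan. The chosen key step lies nearer the edge of its known scope (β-substituted alkene, ortho-alkoxy aryl bromide).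
- **Against it here.** The ring A two-carbon building block for A1 is not commercial. The quinone methide can tautomerise to a conjugated vinyl phenol, which would erase C3. Ring A needs the deactivating ester so that only the guaiacyl phenol is oxidised, and that ester must later be brought to the aldehyde level beside a free primary alcohol and phenols.
- **Comparison.** Control of C2 by C3 through a reversible, trans-selective closure is the same in both plans (equal). The tautomerisation risk is the counterpart of the elimination risk in step 9 (equal). Structurally the alternative's key step makes one C–O bond, one ring and one stereocentre, whereas step 7 makes two C–C bonds and both stereocentres but no ring. Step economy is about equal once the ester adjustment is counted.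

**Alternative 2:** The cut is C3–C3a, formed by a 1,2-shift.

- **Forward key step.** The (R)-flavanone A3 would react with PhI(OAc)2 (trivalent iodine) and acid in trimethyl orthoformate. Enol ether formation, iodination at the CH2 carbon and migration of the ring A carbon with loss of iodobenzene would give the trans ester A4.
- **In its favour.** The reaction type is documented for flavanones and gives the trans 2-aryl-3-carboxylate directly, so the whole core arises in very few steps. The C5 bromide would allow the arm to be attached by a Heck reaction, which needs no phosphonate synthesis; this is equal to or better than the aldehyde olefination. The alternative is the better plan on step count.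
- **Against it here.** Stereochemical information flows from C2 to C3, yet the flavanone C2 is labile through ring opening to the chalcone form, particularly with an electron-rich C2 aryl group and in the strongly acidic medium of the contraction. Migration of the guaiacyl ring (isoflavone formation) and dehydrogenation compete. The enantioselective preparation of A3 is a problem of its own.
- **Comparison.** Mechanistically the chosen plan places the non-correctable centre C3 under direct catalyst control and lets the labile C2 follow. The alternative does the reverse, and that is its main weakness. Structurally its key step builds C3–C3a and the ring at once, which is more per step than step 7.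

**Alternative 3:** The cuts are C3–CH2OH and O1–C2.

- **Forward key step.** Stilbene A5 and formaldehyde would be combined under a chiral confined imidodiphosphorimidate Brønsted acid. C3 attacks the activated formaldehyde, and the ring A phenol captures the C2 cation to give alcohol A6.
- **In its favour.** Ring, both stereocentres and the hydroxymethyl carbon would arise from a flat, easily made stilbene in one catalytic operation with no stoichiometric organometallic. On step and atom economy this is the best of the four plans.
- **Against it here.** An acyclic 1,2-diaryl alkene with phenol capture is not an established member of this catalyst family's Prins chemistry. Both alkene carbons are benzylic to oxygen-activated rings, so the site of C–C bond formation is not secured. The phenol can react with formaldehyde first (chromane-type or ring hydroxymethylation products). Enantio-induction must be exerted in a stepwise cationic process. The catalyst needs a multi-step synthesis.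
- **Comparison.** Structurally it achieves more per step than step 7. Mechanistically step 7 rests on a precedented catalytic class, with anti addition fixed by the alkene geometry, while the alternative depends on selectivities for which no close model exists. The chosen plan is longer but the more defensible.

Key step: step 7

Remarks before the steps:
- Assumption: silyl ether 8 is a catalogue compound.
- Assumption: the antipode of MandyPhos that gives (1R,2S)-13 is chosen from a small-scale run; both antipodes are sold.
- Design changes from the simplest scheme: pinacol on boron is replaced by the bulkier cis-1,2-dimethylacenaphthylene-1,2-diol ("mac"), because β-substituted alkenyl pinacol ate complexes tend towards direct transmetalation. The guaiacyl phenol is protected as a triisopropylsilyl ether and the primary alcohol as a tert-butyldiphenylsilyl ether, so that both survive the acid ring closure and no re-protection is needed.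

## Steps

Step 1
Reactants: 1 5-bromovanillin (3-bromo-4-hydroxy-5-methoxybenzaldehyde)
Product: 2 3-bromo-5-methoxy-4-(methoxymethoxy)benzaldehyde
Conditions: MOMCl, i-Pr2NEt, CH2Cl2, 0 °C → rt
Reagents that add atoms: chloromethyl methyl ether, COCCl
Why: Williamson-type O-alkylation of the acidic phenol with a reactive α-chloro ether; the aldehyde and the aryl bromide are inert.

Step 2
Reactants: 2 3-bromo-5-methoxy-4-(methoxymethoxy)benzaldehyde
Product: 3 2-[3-bromo-5-methoxy-4-(methoxymethoxy)phenyl]-1,3-dioxolane
Conditions: TMSOCH2CH2OTMS, TMSOTf (5 mol%), CH2Cl2, −78 → −20 °C; pyridine quench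
Reagents that add atoms: 1,2-bis(trimethylsilyloxy)ethane, C[Si](C)(C)OCCO[Si](C)(C)C
Why: Noyori acetalisation, driven by formation of hexamethyldisiloxane; the aprotic, cold conditions leave the methoxymethyl acetal unexchanged.

Step 3
Reactants: 4 4-bromo-2-methoxyphenol
Product: 5 (4-bromo-2-methoxyphenoxy)triisopropylsilane
Conditions: TIPSCl, imidazole, DMF, rt
Reagents that add atoms: triisopropylsilyl chloride, CC(C)[Si](Cl)(C(C)C)C(C)C
Why: imidazole-mediated silylation of a phenol; the bulky silyl ether should tolerate aryllithium, cold base and aqueous acid, and leave with fluoride.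

Step 4
Reactants: 6 acenaphthoquinone (acenaphthylene-1,2-dione)
Product: 7 cis-1,2-dimethyl-1,2-dihydroacenaphthylene-1,2-diol (mac diol, meso)
Conditions: AlMe3 (excess), toluene, 0 °C → rt; 1 M HCl work-up
Reagents that add atoms: trimethylaluminium, C[Al](C)C
Why: double 1,2-addition of methyl to the α-diketone; the second methyl should enter anti to the bulky aluminium alkoxide, so both hydroxyls end on one face (cis diol), the isomer able to chelate boron.

Step 5
Reactants: 8 tert-butyl(diphenyl)(prop-2-yn-1-yloxy)silane; 7 cis-1,2-dimethyl-1,2-dihydroacenaphthylene-1,2-diol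
Product: 10 (E)-3-(tert-butyldiphenylsilyloxy)prop-1-enylboronic acid mac ester, via catechol alkenylboronate 9 (not isolated)
Conditions: catecholborane (1.1 equiv), neat, 70 °C; then 7, THF, rt
Reagents that add atoms: catecholborane, B1Oc2ccccc2O1
Why: syn hydroboration of the terminal alkyne puts boron on the terminal carbon and gives only the (E)-alkene; aryloxy boron esters then exchange readily with a chelating aliphatic cis-diol (transesterification).

Step 6
Reactants: 5 (4-bromo-2-methoxyphenoxy)triisopropylsilane; 10 (E)-3-(tert-butyldiphenylsilyloxy)prop-1-enylboronic acid mac ester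
Product: 12 lithium (E)-[3-(tert-butyldiphenylsilyloxy)prop-1-enyl][3-methoxy-4-(triisopropylsilyloxy)phenyl](mac)borate, via aryllithium 11 (not isolated)
Conditions: t-BuLi (2.0 equiv), Et2O, −78 °C; then 10, −78 °C → rt; solvent removed, used crude
Reagents that add atoms: tert-butyllithium, [Li]C(C)(C)C
Why: bromine–lithium exchange (the second equivalent destroys t-BuBr) followed by addition of the aryllithium to trigonal boron gives the four-coordinate borate; the para silyl ether cannot migrate to the lithiated carbon.

Step 7
Reactants: 12 lithium (E)-[3-(tert-butyldiphenylsilyloxy)prop-1-enyl][3-methoxy-4-(triisopropylsilyloxy)phenyl](mac)borate; 3 2-[3-bromo-5-methoxy-4-(methoxymethoxy)phenyl]-1,3-dioxolane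
Product: 13 (1R,2S)-3-(tert-butyldiphenylsilyloxy)-2-[5-(1,3-dioxolan-2-yl)-3-methoxy-2-(methoxymethoxy)phenyl]-1-[3-methoxy-4-(triisopropylsilyloxy)phenyl]propylboronic acid mac ester
Conditions: Pd(OAc)2 (3 mol%), MandyPhos C52H50FeN2P2 (one antipode, 3.6 mol%), KOTf (2 equiv), THF, 60 °C
Reagents that add atoms: none
Why: Zerovalent palladium formed from Pd(OAc)2 and the ferrocenyl diphosphine inserts into the C–Br bond of 3, and KOTf removes bromide as KBr so that a cationic arylpalladium species with a free site results. This cation binds the alkene of 12 and induces a 1,2-shift of the guaiacyl group from boron to the boron-bearing carbon, antiperiplanar to palladium, which becomes σ-bound to the carbon carrying the silyloxymethyl group. Reductive elimination with retention then joins that carbon to the ring A aryl group and returns zerovalent palladium. The closest known reaction type is the enantioselective palladium/MandyPhos conjunctive cross-coupling of β-substituted alkenylboron ate complexes bearing the mac diol with aryl electrophiles. No ring is closed. The carbon that becomes C3 is set by the alkene face that the chiral arylpalladium cation occupies (ligand control). The carbon that becomes C2 is fixed relative to it by the anti relation of migration and palladation across the (E)-alkene (substrate geometry), which gives the (1R,2S) isomer with boron and the new aryl group syn in the zigzag drawing. The step needs the metallate shift to win over direct boron-to-palladium transfer and over β-hydride or β-silyloxy elimination: the congested mac ester shields the boronate oxygens that mediate transmetalation, the electron-rich guaiacyl group migrates readily, and the wide-bite-angle ligand speeds reductive elimination.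

Step 8
Reactants: 13 (1R,2S)-configured mac boronate
Product: 14 (1R,2S)-3-(tert-butyldiphenylsilyloxy)-2-[5-(1,3-dioxolan-2-yl)-3-methoxy-2-(methoxymethoxy)phenyl]-1-[3-methoxy-4-(triisopropylsilyloxy)phenyl]propan-1-ol
Conditions: 30% H2O2, 3 M NaOH, THF, 0 °C → rt
Reagents that add atoms: hydrogen peroxide, OO
Why: oxidation of the organoboronate by hydroperoxide addition to boron and 1,2-shift of carbon from boron to oxygen with retention, so C1 stays R; acetals and the bulky silyl ethers should tolerate cold dilute base for the short reaction time.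

Step 9
Reactants: 14 (1R,2S)-configured benzylic alcohol
Product: 16 (2R,3S)-3-[(tert-butyldiphenylsilyloxy)methyl]-7-methoxy-2-[3-methoxy-4-(triisopropylsilyloxy)phenyl]-2,3-dihydro-1-benzofuran-5-carbaldehyde, via unmasked phenol aldehyde 15 (not isolated)
Conditions: 3 M aq. HCl/THF (1:4), 40 °C
Reagents that add atoms: water, O
Why: acetal hydrolysis frees the aldehyde and the ring A phenol; the benzylic alcohol then ionises (cation stabilised by the para silyloxy group) and is captured by the phenol in an SN1 cyclodehydration (5-exo closure) that is reversible and settles on the trans isomer, with C3 untouched. The tert-butyldiphenylsilyl and aryl triisopropylsilyl ethers are the acid-stable members of their class.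

Step 10
Reactants: 17 3,5-dihydroxybenzyl alcohol
Product: 18 tert-butyl{[3,5-bis(tert-butyldimethylsilyloxy)phenyl]methoxy}dimethylsilane
Conditions: TBSCl (3.5 equiv), imidazole, DMF, rt
Reagents that add atoms: tert-butyldimethylsilyl chloride, CC(C)(C)[Si](C)(C)Cl
Why: exhaustive imidazole-mediated silylation of two phenols and one primary alcohol.

Step 11
Reactants: 18 tris(silyl) ether
Product: 19 3,5-bis(tert-butyldimethylsilyloxy)benzyl bromide
Conditions: Ph3PBr2, CH2Cl2, 0 °C → rt
Reagents that add atoms: triphenylphosphine dibromide, BrP(Br)(c1ccccc1)(c1ccccc1)c1ccccc1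
Why: direct conversion of an alkyl silyl ether to the bromide through an alkoxyphosphonium ion and SN2 attack of bromide at the benzylic carbon; aryl silyl ethers cannot be displaced at an sp2 carbon and remain.

Step 12
Reactants: 19 3,5-bis(tert-butyldimethylsilyloxy)benzyl bromide
Product: 20 diethyl [3,5-bis(tert-butyldimethylsilyloxy)benzyl]phosphonate
Conditions: P(OEt)3, neat, 130 °C
Reagents that add atoms: triethyl phosphite, CCOP(OCC)OCC
Why: Michaelis–Arbuzov reaction of a reactive benzylic bromide; the volatile bromoethane leaves the mixture.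

Step 13
Reactants: 16 (2R,3S)-dihydrobenzofuran-5-carbaldehyde; 20 diethyl [3,5-bis(tert-butyldimethylsilyloxy)benzyl]phosphonate
Product: 21 (2R,3S)-5-{(E)-2-[3,5-bis(tert-butyldimethylsilyloxy)phenyl]ethenyl}-3-[(tert-butyldiphenylsilyloxy)methyl]-7-methoxy-2-[3-methoxy-4-(triisopropylsilyloxy)phenyl]-2,3-dihydro-1-benzofuran
Conditions: NaN(SiMe3)2, THF, 0 °C → rt (aldehyde added to the preformed anion)
Reagents that add atoms: none
Why: Horner–Wadsworth–Emmons olefination; benzyl phosphonate anions give (E)-stilbenes with aryl aldehydes. The non-nucleophilic amide base should spare the silyl ethers, and with the phenol protected the C2 ether cannot open.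

Step 14
Reactants: 21 tetrasilyl ether of gnetofuran A
Product: 22 gnetofuran A, 5-{(E)-2-[(2R,3S)-2-(4-hydroxy-3-methoxyphenyl)-3-(hydroxymethyl)-7-methoxy-2,3-dihydro-1-benzofuran-5-yl]ethenyl}benzene-1,3-diol
Conditions: Bu4NF, AcOH (1:1), THF, 0 °C → rt
Reagents that add atoms: none
Why: fluoride-induced cleavage of all four Si–O bonds; the acetic acid buffer keeps the liberated phenoxides protonated so that O1–C2 should not open and the stilbene is not exposed to strong base.

## Compound list

1 | 5-bromovanillin | COc1cc(C=O)cc(Br)c1O | starting material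
2 | 3-bromo-5-methoxy-4-(methoxymethoxy)benzaldehyde | COCOc1c(Br)cc(C=O)cc1OC | intermediate
3 | 2-[3-bromo-5-methoxy-4-(methoxymethoxy)phenyl]-1,3-dioxolane | COCOc1c(Br)cc(C2OCCO2)cc1OC | intermediate
4 | 4-bromo-2-methoxyphenol | COc1cc(Br)ccc1O | starting material
5 | (4-bromo-2-methoxyphenoxy)triisopropylsilane | COc1cc(Br)ccc1O[Si](C(C)C)(C(C)C)C(C)C | intermediate
6 | acenaphthoquinone | O=C1C(=O)c2cccc3cccc1c23 | starting material
7 | cis-1,2-dimethyl-1,2-dihydroacenaphthylene-1,2-diol (mac diol) | C[C@@]1(O)c2cccc3cccc(c23)[C@]1(C)O | intermediate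
8 | tert-butyl(diphenyl)(prop-2-yn-1-yloxy)silane | C#CCO[Si](c1ccccc1)(c1ccccc1)C(C)(C)C | starting material
9 | 2-[(E)-3-(tert-butyldiphenylsilyloxy)prop-1-enyl]-1,3,2-benzodioxaborole (not isolated) | CC(C)(C)[Si](c1ccccc1)(c1ccccc1)OC/C=C/B1Oc2ccccc2O1 | intermediate
10 | (E)-3-(tert-butyldiphenylsilyloxy)prop-1-enylboronic acid mac ester | CC(C)(C)[Si](c1ccccc1)(c1ccccc1)OC/C=C/B1O[C@]2(C)c3cccc4cccc(c34)[C@]2(C)O1 | intermediate
11 | [3-methoxy-4-(triisopropylsilyloxy)phenyl]lithium (not isolated) | [Li]c1ccc(O[Si](C(C)C)(C(C)C)C(C)C)c(OC)c1 | intermediate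
12 | lithium (E)-[3-(tert-butyldiphenylsilyloxy)prop-1-enyl][3-methoxy-4-(triisopropylsilyloxy)phenyl](mac)borate (configuration at boron undefined) | [Li+].CC(C)(C)[Si](c1ccccc1)(c1ccccc1)OC/C=C/[B-]1(c2ccc(O[Si](C(C)C)(C(C)C)C(C)C)c(OC)c2)O[C@]2(C)c3cccc4cccc(c34)[C@]2(C)O1 | intermediate
13 | (1R,2S)-3-(tert-butyldiphenylsilyloxy)-2-[5-(1,3-dioxolan-2-yl)-3-methoxy-2-(methoxymethoxy)phenyl]-1-[3-methoxy-4-(triisopropylsilyloxy)phenyl]propylboronic acid mac ester | CC(C)[Si](C(C)C)(C(C)C)Oc1ccc(cc1OC)[C@H](B1O[C@]2(C)c3cccc4cccc(c34)[C@]2(C)O1)[C@H](CO[Si](c1ccccc1)(c1ccccc1)C(C)(C)C)c1cc(C2OCCO2)cc(OC)c1OCOC | intermediate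
14 | (1R,2S)-3-(tert-butyldiphenylsilyloxy)-2-[5-(1,3-dioxolan-2-yl)-3-methoxy-2-(methoxymethoxy)phenyl]-1-[3-methoxy-4-(triisopropylsilyloxy)phenyl]propan-1-ol | CC(C)[Si](C(C)C)(C(C)C)Oc1ccc(cc1OC)[C@H](O)[C@H](CO[Si](c1ccccc1)(c1ccccc1)C(C)(C)C)c1cc(C2OCCO2)cc(OC)c1OCOC | intermediate
15 | 3-[(1R,2S)-3-(tert-butyldiphenylsilyloxy)-1-hydroxy-1-(3-methoxy-4-triisopropylsilyloxyphenyl)propan-2-yl]-4-hydroxy-5-methoxybenzaldehyde (not isolated) | CC(C)[Si](C(C)C)(C(C)C)Oc1ccc(cc1OC)[C@H](O)[C@H](CO[Si](c1ccccc1)(c1ccccc1)C(C)(C)C)c1cc(C=O)cc(OC)c1O | intermediate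
16 | (2R,3S)-3-[(tert-butyldiphenylsilyloxy)methyl]-7-methoxy-2-[3-methoxy-4-(triisopropylsilyloxy)phenyl]-2,3-dihydro-1-benzofuran-5-carbaldehyde | COc1cc([C@@H]2Oc3c(OC)cc(C=O)cc3[C@H]2CO[Si](c2ccccc2)(c2ccccc2)C(C)(C)C)ccc1O[Si](C(C)C)(C(C)C)C(C)C | intermediate
17 | 3,5-dihydroxybenzyl alcohol | OCc1cc(O)cc(O)c1 | starting material
18 | tert-butyl{[3,5-bis(tert-butyldimethylsilyloxy)phenyl]methoxy}dimethylsilane | CC(C)(C)[Si](C)(C)OCc1cc(O[Si](C)(C)C(C)(C)C)cc(O[Si](C)(C)C(C)(C)C)c1 | intermediate
19 | 3,5-bis(tert-butyldimethylsilyloxy)benzyl bromide | BrCc1cc(O[Si](C)(C)C(C)(C)C)cc(O[Si](C)(C)C(C)(C)C)c1 | intermediate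
20 | diethyl [3,5-bis(tert-butyldimethylsilyloxy)benzyl]phosphonate | CCOP(=O)(OCC)Cc1cc(O[Si](C)(C)C(C)(C)C)cc(O[Si](C)(C)C(C)(C)C)c1 | intermediate
21 | (2R,3S)-5-{(E)-2-[3,5-bis(tert-butyldimethylsilyloxy)phenyl]ethenyl}-3-[(tert-butyldiphenylsilyloxy)methyl]-7-methoxy-2-[3-methoxy-4-(triisopropylsilyloxy)phenyl]-2,3-dihydro-1-benzofuran | COc1cc([C@@H]2Oc3c(OC)cc(/C=C/c4cc(O[Si](C)(C)C(C)(C)C)cc(O[Si](C)(C)C(C)(C)C)c4)cc3[C@H]2CO[Si](c2ccccc2)(c2ccccc2)C(C)(C)C)ccc1O[Si](C(C)C)(C(C)C)C(C)C | intermediate
22 | gnetofuran A | COc1cc([C@@H]2Oc3c(OC)cc(/C=C/c4cc(O)cc(O)c4)cc3[C@H]2CO)ccc1O | target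

## Step count and least certain steps

Total step count: 14. Longest linear sequence: 8 steps (steps 4, 5, 6, 7, 8, 9, 13, 14, from 6 to 22).

**Step 7 (key step).** The most likely failures are these:
- direct transfer of the guaiacyl or alkenyl group from boron to palladium (Suzuki–Miyaura coupling) instead of the metallate shift, because the alkene is β-substituted and the aryl bromide is ortho-substituted;
- β-elimination from the alkylpalladium intermediate next to the silyloxymethyl group;
- weak facial discrimination if the ortho methoxymethyl oxygen chelates palladium.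

The fallback is an auxiliary-controlled aldol route that sets out from 3 (with 5 through 11 for the aldehyde) and returns at 14. Compound 3 would be coupled with the Reformatsky reagent BrZnCH2CO2Et under Pd(dba)2/P(t-Bu)3 to give ethyl [5-(1,3-dioxolan-2-yl)-3-methoxy-2-(methoxymethoxy)phenyl]acetate F1. Saponification with LiOH would give [5-(1,3-dioxolan-2-yl)-3-methoxy-2-(methoxymethoxy)phenyl]acetic acid F2. Activation as the pivaloyl mixed anhydride and acylation of lithiated (R)-4-benzyloxazolidin-2-one would give (R)-4-benzyl-3-(arylacetyl)oxazolidin-2-one F3. Aryllithium 11 would be quenched with DMF to give 3-methoxy-4-(triisopropylsilyloxy)benzaldehyde F4. An Evans syn aldol reaction of F3 with F4 (Bu2BOTf, i-Pr2NEt) would give the (2R,3R) aldol adduct F5. Reductive removal of the auxiliary with LiBH4 would give (1R,2S)-2-[5-(1,3-dioxolan-2-yl)-3-methoxy-2-(methoxymethoxy)phenyl]-1-[3-methoxy-4-(triisopropylsilyloxy)phenyl]propane-1,3-diol F6. Selective silylation of its primary hydroxyl (TBDPSCl, imidazole) leads to 14.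

**Step 9.** The most likely failures are partial loss of the silyl ethers, loss of the C3 proton from the benzylic cation followed by re-protonation (erosion of C3), and intermolecular capture of the cation or of released formaldehyde by the electron-rich rings. All three are favoured because the para silyloxy group makes ionisation slower than for a free phenol and so calls for stronger acid.

The fallback sets out from 14 and returns at 22. Bu4NF would first free the phenol and the primary alcohol to give (1R,2S)-2-[5-(1,3-dioxolan-2-yl)-3-methoxy-2-(methoxymethoxy)phenyl]-1-(4-hydroxy-3-methoxyphenyl)propane-1,3-diol F7. With the para phenol free, C2 ionises through the quinone methide at low acidity, so dilute HCl in wet THF at rt should give (2R,3S)-2-(4-hydroxy-3-methoxyphenyl)-3-(hydroxymethyl)-7-methoxy-2,3-dihydro-1-benzofuran-5-carbaldehyde F8. Silylation (TBSCl, imidazole) would give the bis(tert-butyldimethylsilyl) ether F9. Olefination with 20 as in step 13 would give the tetrakis(tert-butyldimethylsilyl) ether of gnetofuran A F10, and Bu4NF/AcOH would give 22.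

**Step 13.** The most likely failures are base-induced loss of an aryl silyl group, after which the phenoxide opens the dihydrofuran through the quinone methide, and sluggish addition to the electron-rich aldehyde.

The fallback sets out from 16 and returns at 21. Wittig methylenation (Ph3P=CH2) would give (2R,3S)-3-[(tert-butyldiphenylsilyloxy)methyl]-5-ethenyl-7-methoxy-2-[3-methoxy-4-(triisopropylsilyloxy)phenyl]-2,3-dihydro-1-benzofuran F11. A Mizoroki–Heck reaction (Pd(OAc)2, P(o-tol)3, Et3N, DMF, 90 °C) with 1-iodo-3,5-bis(tert-butyldimethylsilyloxy)benzene F12, made from 5-iodoresorcinol with TBSCl and imidazole, would give 21 under only weakly basic conditions.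

**Step 5.** The most likely failures are incomplete terminal selectivity of the hydroboration and incomplete displacement of catechol by the hindered tertiary diol.

The fallback sets out from 8 and returns at 10. Hydroboration with pinacolborane catalysed by Cp2Zr(H)Cl would give (E)-3-(tert-butyldiphenylsilyloxy)prop-1-enylboronic acid pinacol ester F13. Oxidative removal of pinacol (NaIO4, NH4OAc, acetone/water) would give (E)-3-(tert-butyldiphenylsilyloxy)prop-1-enylboronic acid F14. Condensation with 7 over MgSO4 in CH2Cl2 would give 10.

## Further compounds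

F1 | step 7 | ethyl [5-(1,3-dioxolan-2-yl)-3-methoxy-2-(methoxymethoxy)phenyl]acetate | CCOC(=O)Cc1cc(C2OCCO2)cc(OC)c1OCOC
F2 | step 7 | [5-(1,3-dioxolan-2-yl)-3-methoxy-2-(methoxymethoxy)phenyl]acetic acid | OC(=O)Cc1cc(C2OCCO2)cc(OC)c1OCOC
F3 | step 7 | (R)-4-benzyl-3-{[5-(1,3-dioxolan-2-yl)-3-methoxy-2-(methoxymethoxy)phenyl]acetyl}oxazolidin-2-one | O=C(Cc1cc(C2OCCO2)cc(OC)c1OCOC)N1[C@H](Cc2ccccc2)COC1=O
F4 | step 7 | 3-methoxy-4-(triisopropylsilyloxy)benzaldehyde | COc1cc(C=O)ccc1O[Si](C(C)C)(C(C)C)C(C)C
F5 | step 7 | (R)-4-benzyl-3-{(2R,3R)-2-[5-(1,3-dioxolan-2-yl)-3-methoxy-2-(methoxymethoxy)phenyl]-3-hydroxy-3-[3-methoxy-4-(triisopropylsilyloxy)phenyl]propanoyl}oxazolidin-2-one | CC(C)[Si](C(C)C)(C(C)C)Oc1ccc(cc1OC)[C@H](O)[C@H](C(=O)N1[C@H](Cc2ccccc2)COC1=O)c1cc(C2OCCO2)cc(OC)c1OCOC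
F6 | step 7 | (1R,2S)-2-[5-(1,3-dioxolan-2-yl)-3-methoxy-2-(methoxymethoxy)phenyl]-1-[3-methoxy-4-(triisopropylsilyloxy)phenyl]propane-1,3-diol | CC(C)[Si](C(C)C)(C(C)C)Oc1ccc(cc1OC)[C@H](O)[C@H](CO)c1cc(C2OCCO2)cc(OC)c1OCOC
F7 | step 9 | (1R,2S)-2-[5-(1,3-dioxolan-2-yl)-3-methoxy-2-(methoxymethoxy)phenyl]-1-(4-hydroxy-3-methoxyphenyl)propane-1,3-diol | Oc1ccc(cc1OC)[C@H](O)[C@H](CO)c1cc(C2OCCO2)cc(OC)c1OCOC
F8 | step 9 | (2R,3S)-2-(4-hydroxy-3-methoxyphenyl)-3-(hydroxymethyl)-7-methoxy-2,3-dihydro-1-benzofuran-5-carbaldehyde | COc1cc([C@@H]2Oc3c(OC)cc(C=O)cc3[C@H]2CO)ccc1O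
F9 | step 9 | (2R,3S)-3-[(tert-butyldimethylsilyloxy)methyl]-2-[4-(tert-butyldimethylsilyloxy)-3-methoxyphenyl]-7-methoxy-2,3-dihydro-1-benzofuran-5-carbaldehyde | COc1cc([C@@H]2Oc3c(OC)cc(C=O)cc3[C@H]2CO[Si](C)(C)C(C)(C)C)ccc1O[Si](C)(C)C(C)(C)C
F10 | step 9 | (2R,3S)-5-{(E)-2-[3,5-bis(tert-butyldimethylsilyloxy)phenyl]ethenyl}-3-[(tert-butyldimethylsilyloxy)methyl]-2-[4-(tert-butyldimethylsilyloxy)-3-methoxyphenyl]-7-methoxy-2,3-dihydro-1-benzofuran | COc1cc([C@@H]2Oc3c(OC)cc(/C=C/c4cc(O[Si](C)(C)C(C)(C)C)cc(O[Si](C)(C)C(C)(C)C)c4)cc3[C@H]2CO[Si](C)(C)C(C)(C)C)ccc1O[Si](C)(C)C(C)(C)C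
F11 | step 13 | (2R,3S)-3-[(tert-butyldiphenylsilyloxy)methyl]-5-ethenyl-7-methoxy-2-[3-methoxy-4-(triisopropylsilyloxy)phenyl]-2,3-dihydro-1-benzofuran | COc1cc([C@@H]2Oc3c(OC)cc(C=C)cc3[C@H]2CO[Si](c2ccccc2)(c2ccccc2)C(C)(C)C)ccc1O[Si](C(C)C)(C(C)C)C(C)C
F12 | step 13 | 1-iodo-3,5-bis(tert-butyldimethylsilyloxy)benzene | Ic1cc(O[Si](C)(C)C(C)(C)C)cc(O[Si](C)(C)C(C)(C)C)c1
F13 | step 5 | (E)-3-(tert-butyldiphenylsilyloxy)prop-1-enylboronic acid pinacol ester | CC(C)(C)[Si](c1ccccc1)(c1ccccc1)OC/C=C/B1OC(C)(C)C(C)(C)O1
F14 | step 5 | (E)-3-(tert-butyldiphenylsilyloxy)prop-1-enylboronic acid | CC(C)(C)[Si](c1ccccc1)(c1ccccc1)OC/C=C/B(O)O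
A1 | alternative 1 | methyl 4-hydroxy-3-[(2S)-1-hydroxy-3-(4-hydroxy-3-methoxyphenyl)propan-2-yl]-5-methoxybenzoate | COc1cc(C[C@H](CO)c2cc(C(=O)OC)cc(OC)c2O)ccc1O
A2 | alternative 1 | methyl (2R,3S)-2-(4-hydroxy-3-methoxyphenyl)-3-(hydroxymethyl)-7-methoxy-2,3-dihydro-1-benzofuran-5-carboxylate | COc1cc([C@@H]2Oc3c(OC)cc(C(=O)OC)cc3[C@H]2CO)ccc1O
A3 | alternative 2 | 4-[(2R)-6-bromo-8-methoxy-4-oxo-3,4-dihydro-2H-chromen-2-yl]-2-methoxyphenyl acetate | COc1cc([C@H]2CC(=O)c3cc(Br)cc(OC)c3O2)ccc1OC(C)=O
A4 | alternative 2 | methyl (2R,3R)-2-(4-acetoxy-3-methoxyphenyl)-5-bromo-7-methoxy-2,3-dihydro-1-benzofuran-3-carboxylate (trans) | COc1cc([C@@H]2Oc3c(OC)cc(Br)cc3[C@H]2C(=O)OC)ccc1OC(C)=O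
A5 | alternative 3 | 4-bromo-2-methoxy-6-[(E)-2-(3-methoxy-4-triisopropylsilyloxyphenyl)ethenyl]phenol | COc1cc(/C=C/c2cc(Br)cc(OC)c2O)ccc1O[Si](C(C)C)(C(C)C)C(C)C
A6 | alternative 3 | [(2R,3S)-5-bromo-7-methoxy-2-(3-methoxy-4-triisopropylsilyloxyphenyl)-2,3-dihydro-1-benzofuran-3-yl]methanol | COc1cc([C@@H]2Oc3c(OC)cc(Br)cc3[C@H]2CO)ccc1O[Si](C(C)C)(C(C)C)C(C)C
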